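**Retrosynthetic overview**

1. Numbering (eudesmane type): C1 = CH bearing the benzylic CH2; C2, C3 = CH2; C4 = CH(CH3); C5=C6 = trisubstituted alkene with C5 at the ring fusion; C7 = CH(isopropenyl); C8, C9 = CH2; C10 = quaternary C(CH3). Ring A = C5–C10, ring B = C1–C5 plus C10.
2. Last cuts: the aryl formyl group (Vilsmeier–Haack) and the ArCH2–C1 bond (o-quinone methide reductive alkylation of a C1 aldehyde with isovalerylphloroglucinol).
3. Ring B is cut at C2–C3 and C4–C5. C3–C4 with the C4 methyl is crotonaldehyde, whose formyl group on C3 is a traceless activator. The other piece is a ring A alkenylboronate (boron on C5) whose C10 carries an α-substituted acrylate (C1, C2 and the future benzylic carbon).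
4. Enabling feature: C5 is the sp2 fusion carbon next to quaternary C10, so a C5 alkenyl nucleophile comes regiospecifically from a ring A ketone. C2 is three bonds away (C5–C10–C1–C2) and is the β-carbon of an acrylate built on the exocyclic carbon of C1. One rhodium-catalysed conjugate addition/Michael ring closure can therefore make both bonds.
5. Ring order: ring A is bought as (S)-carvone (C7), C10 is set by reductive alkylation, ring B is closed in the key step, and the arene is attached at the end.

Key step: step 5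

Remark: in the systematic names the naphthalene locants 4a, 5, 6, 7, 8, 8a correspond to C5, C6, C7, C8, C9, C10.
Remark: the sense of induction of the diene ligand in step 5 is assigned by analogy with (E)-enones and is an assumption; compound 21 is made in step 9 although it can also be bought.

**Route**

Step 1
Reactants: 1 (S)-(+)-carvone; 2 methyl bromoacetate
Product: 4 methyl 2-[(1S,4S)-1-methyl-2-oxo-4-(prop-1-en-2-yl)cyclohexyl]acetate, via lithium enolate 3 (not isolated)
Conditions: LiBH(s-Bu)3 (1.05 equiv), THF, −78 °C; then 2 (1.5 equiv), −78 → 0 °C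
Reagents that add atoms: none
Why: Conjugate hydride reduction of the β-unsubstituted enone should give the tetrasubstituted C10 enolate regiospecifically, and its alkylation (reductive alkylation of an enone) should proceed by axial attack on the half-chair with equatorial isopropenyl, which places the acetate chain cis to the isopropenyl group and sets C10.

Step 2
Reactants: 4 methyl 2-[(1S,4S)-1-methyl-2-oxo-4-(prop-1-en-2-yl)cyclohexyl]acetate
Product: 6 methyl 2-[(1S,4S)-1-methyl-4-(prop-1-en-2-yl)-2-(trifluoromethanesulfonyloxy)cyclohex-2-en-1-yl]acetate, via potassium enolate 5 (not isolated)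
Conditions: KN(SiMe3)2 (1.1 equiv), THF, −78 °C; N-(5-chloropyridin-2-yl)bis(trifluoromethanesulfonimide) (1.2 equiv), −78 → 0 °C
Reagents that add atoms: N-(5-chloropyridin-2-yl)-1,1,1-trifluoro-N-(trifluoromethylsulfonyl)methanesulfonamide, O=S(=O)(N(c1ccc(Cl)cn1)S(=O)(=O)C(F)(F)F)C(F)(F)F
Why: The ketone can enolise only towards C6 because C10 is quaternary and it is more acidic than the ester, so O-sulfonylation of the potassium enolate (enol triflate formation) should fix the C5=C6 double bond without forming a stereocentre.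

Step 3
Reactants: 6 methyl 2-[(1S,4S)-1-methyl-4-(prop-1-en-2-yl)-2-(trifluoromethanesulfonyloxy)cyclohex-2-en-1-yl]acetate
Product: 10 methyl 2-[(1S,4S)-1-methyl-4-(prop-1-en-2-yl)-2-(trifluoromethanesulfonyloxy)cyclohex-2-en-1-yl]prop-2-enoate, via lithium ester enolate 7 (not isolated), via Mannich base 8 (not isolated), via trimethylammonium iodide 9 (not isolated)
Conditions: LiN(i-Pr)2 (1.1 equiv), THF, −78 °C; Me2N=CH2+ I− (1.5 equiv), −78 → 0 °C; then MeI (excess), 25 °C; then aq. NaHCO3, 25 °C
Reagents that add atoms: N,N-dimethylmethyleneiminium iodide, C[N+](C)=C.[I-]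
Why: Aminomethylation of the ester enolate, N-methylation and E1cB loss of trimethylamine (Mannich methylenation with Eschenmoser's salt) should turn the acetate CH2 (C1) into the α-substituted acrylate whose CH2 terminus is C2, the enol triflate being inert to one equivalent of amide base at −78 °C.

Step 4
Reactants: 10 methyl 2-[(1S,4S)-1-methyl-4-(prop-1-en-2-yl)-2-(trifluoromethanesulfonyloxy)cyclohex-2-en-1-yl]prop-2-enoate
Product: 11 methyl 2-[(1R,4S)-1-methyl-4-(prop-1-en-2-yl)-2-(4,4,5,5-tetramethyl-1,3,2-dioxaborolan-2-yl)cyclohex-2-en-1-yl]prop-2-enoate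
Conditions: B2pin2 (1.3 equiv), PdCl2(dppf) (5 mol%), KOAc (3 equiv), 1,4-dioxane, 80 °C
Reagents that add atoms: bis(pinacolato)diboron, CC1(C)OB(OC1(C)C)B1OC(C)(C)C(C)(C)O1
Why: Miyaura borylation (oxidative addition of the alkenyl triflate to zerovalent palladium, acetate-assisted transmetallation, reductive elimination) should place boron on C5 without moving the double bond and without touching the acrylate; the descriptor at C10 changes only because of the priority rules.

Step 5
Reactants: 11 methyl 2-[(1R,4S)-1-methyl-4-(prop-1-en-2-yl)-2-(4,4,5,5-tetramethyl-1,3,2-dioxaborolan-2-yl)cyclohex-2-en-1-yl]prop-2-enoate; 12 (E)-crotonaldehyde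
Product: 15 methyl (1R,3S,4S,6S,8aS)-3-formyl-4,8a-dimethyl-6-(prop-1-en-2-yl)-1,2,3,4,6,7,8,8a-octahydronaphthalene-1-carboxylate, via alkenylrhodium species 13 (not isolated), via open-chain rhodium enolate 14 (not isolated)
Conditions: [RhCl(C2H4)2]2 (2.5 mol%), (1R,4R)-2,5-diphenylbicyclo[2.2.2]octa-2,5-diene (5.5 mol%), KOH (20 mol%), 12 (3 equiv), 1,4-dioxane/H2O 10:1, 40 °C
Reagents that add atoms: none
Why: Proposed new method: transmetallation of the C5 boronate to monovalent rhodium gives alkenylrhodium 13, which adds 1,4 to crotonaldehyde (C4–C5 bond) to give the oxa-π-allyl rhodium enolate 14; this enolate attacks through C3 the CH2 terminus (C2) of the acrylate held on C10 (C2–C3 bond), and water protonates the resulting ester enolate at C1 and returns Rh–OH. The closest known reaction types are the Hayashi–Miyaura asymmetric 1,4-addition of alkenylboron reagents to enals and the rhodium-catalysed tandem conjugate addition–Michael cyclisation of rhodium enolates onto tethered acceptors, which have not been combined as an intermolecular/intramolecular [4+2] annulation on an α-quaternary cycloalkenylboronate. Ring B is closed in the 6-endo-trig (enolexo) mode. C4 is controlled by the diene ligand (addition to the Si face of the enal β-carbon, the sense expected from the quadrant model for (E)-enones), C1 by protonation of the exocyclic enolate from the face opposite to the axial C10 and C4 methyl groups, and C3 should settle as the equatorial epimer and is erased in step 6. The step needs the alkenylrhodium to choose the enal over its own acrylate, which the substrate secures because C5 cannot reach C2 without forming a four-membered ring and the enal is in excess, and it needs ring closure to beat protonolysis of 14, which the six-membered transition state and the low water content favour.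

Step 6
Reactants: 15 methyl (1R,3S,4S,6S,8aS)-3-formyl-4,8a-dimethyl-6-(prop-1-en-2-yl)-1,2,3,4,6,7,8,8a-octahydronaphthalene-1-carboxylate
Product: 16 methyl (1R,4S,6S,8aS)-4,8a-dimethyl-6-(prop-1-en-2-yl)-1,2,3,4,6,7,8,8a-octahydronaphthalene-1-carboxylate
Conditions: RhCl(PPh3)3 (1.1 equiv), toluene, 110 °C
Reagents that add atoms: none
Why: Tsuji–Wilkinson decarbonylation (oxidative addition of the formyl C–H bond to monovalent rhodium, CO extrusion, C–H reductive elimination) should remove the activating formyl group so that C3 becomes CH2, the ester and the hindered tri- and 1,1-disubstituted alkenes being poor partners for the acylrhodium hydride.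

Step 7
Reactants: 16 methyl (1R,4S,6S,8aS)-4,8a-dimethyl-6-(prop-1-en-2-yl)-1,2,3,4,6,7,8,8a-octahydronaphthalene-1-carboxylate
Product: 17 [(1R,4S,6S,8aS)-4,8a-dimethyl-6-(prop-1-en-2-yl)-1,2,3,4,6,7,8,8a-octahydronaphthalen-1-yl]methanol
Conditions: i-Bu2AlH (2.5 equiv), CH2Cl2, −78 → 0 °C; aq. potassium sodium tartrate work-up
Reagents that add atoms: none
Why: Hydride reduction of the methyl ester should give the primary alcohol under non-basic conditions, so the C1 stereocentre is not touched.

Step 8
Reactants: 17 [(1R,4S,6S,8aS)-4,8a-dimethyl-6-(prop-1-en-2-yl)-1,2,3,4,6,7,8,8a-octahydronaphthalen-1-yl]methanol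
Product: 18 (1R,4S,6S,8aS)-4,8a-dimethyl-6-(prop-1-en-2-yl)-1,2,3,4,6,7,8,8a-octahydronaphthalene-1-carbaldehyde
Conditions: Dess–Martin periodinane (1.3 equiv), NaHCO3, CH2Cl2, 0 → 25 °C; used without storage
Reagents that add atoms: none
Why: Dess–Martin oxidation under buffered conditions should give the α-branched aldehyde without epimerisation at C1.

Step 9
Reactants: 19 phloroglucinol; 20 isovaleryl chloride
Product: 21 3-methyl-1-(2,4,6-trihydroxyphenyl)butan-1-one
Conditions: AlCl3 (3.5 equiv), nitrobenzene/CH2Cl2, 25 → 60 °C; aq. HCl work-up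
Reagents that add atoms: none
Why: Friedel–Crafts C-acylation of the electron-rich triol should stop at monoacylation because the first acyl group deactivates the ring.

Step 10
Reactants: 18 (1R,4S,6S,8aS)-4,8a-dimethyl-6-(prop-1-en-2-yl)-1,2,3,4,6,7,8,8a-octahydronaphthalene-1-carbaldehyde; 21 3-methyl-1-(2,4,6-trihydroxyphenyl)butan-1-one
Product: 23 1-(2,4,6-trihydroxy-3-{[(1S,4S,6S,8aS)-4,8a-dimethyl-6-(prop-1-en-2-yl)-1,2,3,4,6,7,8,8a-octahydronaphthalen-1-yl]methyl}phenyl)-3-methylbutan-1-one, via o-quinone methide 22 (not isolated)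
Conditions: 21 (2 equiv), L-proline (20 mol%), diethyl 2,6-dimethyl-1,4-dihydropyridine-3,5-dicarboxylate (Hantzsch ester, 1.3 equiv), CH2Cl2/EtOH, 25 °C
Reagents that add atoms: none
Why: Amine-catalysed Knoevenagel-type condensation of the aldehyde with the C-nucleophilic acylphloroglucinol should give an o-quinone methide that is reduced at once by hydride transfer from the Hantzsch ester (three-component reductive alkylation), which forms the ArCH2–C1 bond and keeps C1 as long as reduction is faster than tautomerisation of the quinone methide.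

Step 11
Reactants: 23 1-(2,4,6-trihydroxy-3-{[(1S,4S,6S,8aS)-4,8a-dimethyl-6-(prop-1-en-2-yl)-1,2,3,4,6,7,8,8a-octahydronaphthalen-1-yl]methyl}phenyl)-3-methylbutan-1-one
Product: 25 2,4,6-trihydroxy-3-(3-methylbutanoyl)-5-{[(1S,4S,6S,8aS)-4,8a-dimethyl-6-(prop-1-en-2-yl)-1,2,3,4,6,7,8,8a-octahydronaphthalen-1-yl]methyl}benzaldehyde, via aryl iminium chloride 24 (not isolated)
Conditions: POCl3 (1.5 equiv), DMF (3 equiv), EtOAc, 0 → 25 °C; then H2O, 50 °C
Reagents that add atoms: N,N-dimethylformamide, CN(C)C=O; water, O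
Why: Vilsmeier–Haack formylation should occur at the only free position of the electron-rich ring and hydrolysis of the iminium salt should give the target, the isolated alkenes being too weakly nucleophilic to react with the chloroiminium reagent at this temperature.

**Compound list**

1 | (S)-(+)-carvone, (5S)-2-methyl-5-(prop-1-en-2-yl)cyclohex-2-en-1-one | CC1=CC[C@@H](CC1=O)C(C)=C | starting material
2 | methyl bromoacetate | COC(=O)CBr | starting material
3 | lithium (5S)-2-methyl-5-(prop-1-en-2-yl)cyclohex-1-en-1-olate | C=C(C)[C@@H]1CC([O-])=C(C)CC1.[Li+] | intermediate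
4 | methyl 2-[(1S,4S)-1-methyl-2-oxo-4-(prop-1-en-2-yl)cyclohexyl]acetate (acetate chain cis to isopropenyl) | C=C(C)[C@@H]1CC(=O)[C@@](CC(=O)OC)(C)CC1 | intermediate
5 | potassium (3S,6S)-6-(2-methoxy-2-oxoethyl)-6-methyl-3-(prop-1-en-2-yl)cyclohex-1-en-1-olate | C=C(C)[C@@H]1C=C([O-])[C@@](CC(=O)OC)(C)CC1.[K+] | intermediate
6 | methyl 2-[(1S,4S)-1-methyl-4-(prop-1-en-2-yl)-2-(trifluoromethanesulfonyloxy)cyclohex-2-en-1-yl]acetate | C=C(C)[C@@H]1C=C(OS(=O)(=O)C(F)(F)F)[C@@](CC(=O)OC)(C)CC1 | intermediate
7 | lithium ester enolate of 6 | C=C(C)[C@@H]1C=C(OS(=O)(=O)C(F)(F)F)[C@@](C=C([O-])OC)(C)CC1.[Li+] | intermediate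
8 | methyl 3-(dimethylamino)-2-[(1S,4S)-1-methyl-4-(prop-1-en-2-yl)-2-(trifluoromethanesulfonyloxy)cyclohex-2-en-1-yl]propanoate (Mannich base, both epimers at C2 of the propanoate) | C=C(C)[C@@H]1C=C(OS(=O)(=O)C(F)(F)F)[C@@](C(CN(C)C)C(=O)OC)(C)CC1 | intermediate
9 | N,N,N-trimethylammonium iodide of 8 | C=C(C)[C@@H]1C=C(OS(=O)(=O)C(F)(F)F)[C@@](C(C[N+](C)(C)C)C(=O)OC)(C)CC1.[I-] | intermediate
10 | methyl 2-[(1S,4S)-1-methyl-4-(prop-1-en-2-yl)-2-(trifluoromethanesulfonyloxy)cyclohex-2-en-1-yl]prop-2-enoate | C=C(C)[C@@H]1C=C(OS(=O)(=O)C(F)(F)F)[C@@](C(=C)C(=O)OC)(C)CC1 | intermediate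
11 | methyl 2-[(1R,4S)-1-methyl-4-(prop-1-en-2-yl)-2-(4,4,5,5-tetramethyl-1,3,2-dioxaborolan-2-yl)cyclohex-2-en-1-yl]prop-2-enoate | C=C(C)[C@@H]1C=C(B2OC(C)(C)C(C)(C)O2)[C@@](C(=C)C(=O)OC)(C)CC1 | intermediate
12 | (E)-crotonaldehyde, (2E)-but-2-enal | C/C=C/C=O | starting material
13 | alkenylrhodium species from 11 (rhodium on C5 in place of boron, ligands omitted) | C=C(C)[C@@H]1C=C([Rh])[C@@](C(=C)C(=O)OC)(C)CC1 | intermediate
14 | open-chain rhodium enolate (C4–C5 bond formed, C4 S, O-bound rhodium, ligands omitted) | C=C(C)[C@@H]1C=C([C@@H](C)C=CO[Rh])[C@@](C(=C)C(=O)OC)(C)CC1 | intermediate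
15 | methyl (1R,3S,4S,6S,8aS)-3-formyl-4,8a-dimethyl-6-(prop-1-en-2-yl)-1,2,3,4,6,7,8,8a-octahydronaphthalene-1-carboxylate | C=C(C)[C@@H]1C=C2[C@@H](C)[C@@H](C=O)C[C@@H](C(=O)OC)[C@]2(C)CC1 | intermediate
16 | methyl (1R,4S,6S,8aS)-4,8a-dimethyl-6-(prop-1-en-2-yl)-1,2,3,4,6,7,8,8a-octahydronaphthalene-1-carboxylate | C=C(C)[C@@H]1C=C2[C@@H](C)CC[C@@H](C(=O)OC)[C@]2(C)CC1 | intermediate
17 | [(1R,4S,6S,8aS)-4,8a-dimethyl-6-(prop-1-en-2-yl)-1,2,3,4,6,7,8,8a-octahydronaphthalen-1-yl]methanol | C=C(C)[C@@H]1C=C2[C@@H](C)CC[C@@H](CO)[C@]2(C)CC1 | intermediate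
18 | (1R,4S,6S,8aS)-4,8a-dimethyl-6-(prop-1-en-2-yl)-1,2,3,4,6,7,8,8a-octahydronaphthalene-1-carbaldehyde | C=C(C)[C@@H]1C=C2[C@@H](C)CC[C@@H](C=O)[C@]2(C)CC1 | intermediate
19 | phloroglucinol, benzene-1,3,5-triol | Oc1cc(O)cc(O)c1 | starting material
20 | isovaleryl chloride, 3-methylbutanoyl chloride | CC(C)CC(=O)Cl | starting material
21 | 3-methyl-1-(2,4,6-trihydroxyphenyl)butan-1-one | CC(C)CC(=O)c1c(O)cc(O)cc1O | intermediate
22 | o-quinone methide from 18 and 21 (exocyclic C=C between the benzylic carbon and the ring, geometry open) | C=C(C)[C@@H]1C=C2[C@@H](C)CC[C@@H](C=C3C(=O)C=C(O)C(C(=O)CC(C)C)=C3O)[C@]2(C)CC1 | intermediate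
23 | 1-(2,4,6-trihydroxy-3-{[(1S,4S,6S,8aS)-4,8a-dimethyl-6-(prop-1-en-2-yl)-1,2,3,4,6,7,8,8a-octahydronaphthalen-1-yl]methyl}phenyl)-3-methylbutan-1-one | C=C(C)[C@@H]1C=C2[C@@H](C)CC[C@@H](Cc3c(O)cc(O)c(C(=O)CC(C)C)c3O)[C@]2(C)CC1 | intermediate
24 | aryl N,N-dimethyliminium chloride of 23 (CH=NMe2+ at the free ring position) | C=C(C)[C@@H]1C=C2[C@@H](C)CC[C@@H](Cc3c(O)c(C=[N+](C)C)c(O)c(C(=O)CC(C)C)c3O)[C@]2(C)CC1.[Cl-] | intermediate
25 | 2,4,6-trihydroxy-3-(3-methylbutanoyl)-5-{[(1S,4S,6S,8aS)-4,8a-dimethyl-6-(prop-1-en-2-yl)-1,2,3,4,6,7,8,8a-octahydronaphthalen-1-yl]methyl}benzaldehyde (CNP0564915.1) | C=C(C)[C@@H]1C=C2[C@@H](C)CC[C@@H](Cc3c(O)c(C=O)c(O)c(C(=O)CC(C)C)c3O)[C@]2(C)CC1 | target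

**Step count and risks**

Total step count: 11. Longest linear sequence: 10 steps (1–8, 10, 11); step 9 is a one-step side branch.

Steps most likely to fail:

Step 5 (Proposed new method). The rhodium enolate 14 may be protonated before it closes the ring, because the closure has to build a syn-diaxial C4/C10 dimethyl arrangement; protodeboronation of the hindered boronate is a second drain. The fallback sets out from 11 and 12 and comes back at 15, making the two bonds in two known operations. Boronate 11 and crotonaldehyde 12 are coupled under protic Hayashi–Miyaura conditions ([RhCl(C2H4)2]2, the same diene ligand, KOH, MeOH/H2O 10:1, 25 °C), in which the enolate is protonated at once, to give the open-chain aldehyde F1. F1 is then cyclised by enamine catalysis (pyrrolidine 20 mol%, AcOH 20 mol%, CHCl3, 40 °C), an amine-catalysed intramolecular Michael addition of an aldehyde to an acrylate that is reversible at C3 and gives 15 after hydrolysis of the iminium ion.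

Step 10. Condensation of the hindered α-branched aldehyde may be slow, so that enolisation at C1 (loss of configuration) and capture of the quinone methide by the isopropenyl group of a second molecule compete with hydride transfer. The fallback sets out from 17 and 21 and comes back at 23; it avoids the aldehyde and makes the ArCH2 bond by Negishi coupling.
- Alcohol 17 is converted with I2, PPh3 and imidazole (CH2Cl2, 0 °C) into the iodide F2, and zinc insertion (Zn dust, LiCl, THF, 40 °C) gives the alkylzinc iodide F3.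
- In parallel, 21 is protected with NaH and chloromethyl methyl ether (DMF, 0 °C) as the tris(methoxymethyl) ether F4 and iodinated with N-iodosuccinimide (MeCN, 0 °C) to the aryl iodide F5.
- Coupling of F3 with F5 (Pd(OAc)2 5 mol%, SPhos 10 mol%, THF, 50 °C) gives the coupled tris(methoxymethyl) ether F6, and HCl (cat.) in MeOH at 40 °C removes the three acetals to give 23.

Step 6. The acylrhodium hydride may isomerise the alkenes or add to the C5=C6 bond (hydroacylation) before it loses CO, or decarbonylation of the hindered secondary aldehyde may stall. The fallback sets out from 15 and comes back at 16. Pinnick oxidation (NaClO2, NaH2PO4, 2-methylbut-2-ene, t-BuOH/H2O) gives the carboxylic acid F7. Coupling with 1-hydroxypyridine-2(1H)-thione (N,N'-dicyclohexylcarbodiimide, CH2Cl2, dark) gives the O-acyl thiohydroxamate F8, which is photolysed with t-BuSH (visible light, 25 °C; Barton reductive decarboxylation) to give 16.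

Further compounds
F1 | step 5 | methyl 2-[(1R,4S)-1-methyl-2-[(2S)-4-oxobutan-2-yl]-4-(prop-1-en-2-yl)cyclohex-2-en-1-yl]prop-2-enoate | C=C(C)[C@@H]1C=C([C@@H](C)CC=O)[C@@](C(=C)C(=O)OC)(C)CC1
F2 | step 10 | (1R,4S,6S,8aS)-1-(iodomethyl)-4,8a-dimethyl-6-(prop-1-en-2-yl)-1,2,3,4,6,7,8,8a-octahydronaphthalene | C=C(C)[C@@H]1C=C2[C@@H](C)CC[C@@H](CI)[C@]2(C)CC1
F3 | step 10 | {[(1R,4S,6S,8aS)-4,8a-dimethyl-6-(prop-1-en-2-yl)-1,2,3,4,6,7,8,8a-octahydronaphthalen-1-yl]methyl}zinc iodide | C=C(C)[C@@H]1C=C2[C@@H](C)CC[C@@H](C[Zn]I)[C@]2(C)CC1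
F4 | step 10 | 3-methyl-1-[2,4,6-tris(methoxymethoxy)phenyl]butan-1-one | CC(C)CC(=O)c1c(OCOC)cc(OCOC)cc1OCOC
F5 | step 10 | 1-[3-iodo-2,4,6-tris(methoxymethoxy)phenyl]-3-methylbutan-1-one | CC(C)CC(=O)c1c(OCOC)cc(OCOC)c(I)c1OCOC
F6 | step 10 | 1-[3-{[(1S,4S,6S,8aS)-4,8a-dimethyl-6-(prop-1-en-2-yl)-1,2,3,4,6,7,8,8a-octahydronaphthalen-1-yl]methyl}-2,4,6-tris(methoxymethoxy)phenyl]-3-methylbutan-1-one | C=C(C)[C@@H]1C=C2[C@@H](C)CC[C@@H](Cc3c(OCOC)cc(OCOC)c(C(=O)CC(C)C)c3OCOC)[C@]2(C)CC1
F7 | step 6 | (1R,3S,4S,6S,8aS)-1-(methoxycarbonyl)-4,8a-dimethyl-6-(prop-1-en-2-yl)-1,2,3,4,6,7,8,8a-octahydronaphthalene-3-carboxylic acid (locants as in 15) | C=C(C)[C@@H]1C=C2[C@@H](C)[C@@H](C(=O)O)C[C@@H](C(=O)OC)[C@]2(C)CC1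
F8 | step 6 | 2-thioxopyridin-1(2H)-yl ester of F7 (O-acyl thiohydroxamate) | C=C(C)[C@@H]1C=C2[C@@H](C)[C@@H](C(=O)ON3C=CC=CC3=S)C[C@@H](C(=O)OC)[C@]2(C)CC1
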